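**Strategy.** Ring C of the abietane quinone (C-8, C-9, C-11 to C-14) is taken apart at C-9–C-11 and C-8–C-14, so that C-11 to C-14, with their three oxygens and the isopropyl group, come from a squarate ester. Heating a 4-dienyl-4-silyloxycyclobutenone opens the four-membered ring to a dienylketene, whose ketene carbon C-11 closes onto the ring B vinyl carbon C-9 by 6π electrocyclisation; oxidation then gives the fully substituted quinone in one operation. The precursor is built from di-tert-butyl squarate and a tricyclic ring A/B dienyl iodide lactone, itself made by an enantioselective Diels–Alder reaction and a stereoconvergent bridging alkylation that fixes C-4.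

Key step: step 11

Remark on numbering: abietane numbering is used for all cyclic intermediates (ring A: C-1 to C-5 and C-10; ring B: C-5 to C-10; C-19 is the lactone carbonyl on C-4, C-20 the OCH2 group on C-10). In the "lactone core" C-4 carries an α-methyl and the β-carbonyl, C-10 the β-oxymethylene, and H-5 is α.

Assumption 1: the (S) antipode of the oxazaborolidinium catalyst is taken to direct the diene to the Si face of the α-carbon of enal 5, as assigned from the accepted pre-transition-state model for 2-substituted acroleins. If the sense of induction is the opposite, the (R) catalyst is used and nothing else changes.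

Assumption 2: 5-chloropentanal and di-tert-butyl squarate are taken as purchasable.

**Route**

Step 1
Reactants: 1 methyl sorbate
Product: 3 methyl (3E)-2-methylhexa-3,5-dienoate (racemic), via lithium trienolate 2 (not isolated)
Conditions: LiN(i-Pr)2, THF/HMPA, −78 °C; then MeI, −78 → 0 °C
Reagents that add atoms: iodomethane, CI
Why: Deconjugative α-alkylation, in which the base removes a proton from the terminal methyl group and the extended trienolate is methylated kinetically at the α-carbon, leaves the conjugated (3E)-1,3-diene needed for the cycloaddition; the new stereocentre is deliberately racemic because it is erased and reset in step 5.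

Step 2
Reactants: 4 5-chloropentanal
Product: 5 5-chloro-2-methylidenepentanal
Conditions: aq. CH2O (37%), pyrrolidine (10 mol%), propionic acid (10 mol%), i-PrOH, 45 °C
Reagents that add atoms: formaldehyde, C=O
Why: Organocatalytic α-methylenation (Mannich condensation with formaldehyde followed by elimination of the amine) is a standard route to 2-substituted acroleins and tolerates the primary chloride.

Step 3
Reactants: 3 methyl (3E)-2-methylhexa-3,5-dienoate; 5 5-chloro-2-methylidenepentanal
Product: 6 methyl 2-[(1S,6R)-6-(3-chloropropyl)-6-formylcyclohex-2-en-1-yl]propanoate (both epimers at the propanoate α-carbon)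
Conditions: (S)-o-tolyl oxazaborolidine from α,α-diphenylprolinol (20 mol%), Tf2NH (20 mol%), CH2Cl2, −78 → −40 °C
Reagents that add atoms: none
Why: In this catalytic enantioselective Diels–Alder reaction of a 2-substituted acrolein, the alkyl-bearing diene terminus bonds to the formyl-bearing carbon ("ortho" regiochemistry), the formyl group is expected endo and so ends up cis to the propanoate-bearing carbon, and the chiral oxazaborolidinium cation directs the diene to the Si face of the α-carbon, which sets C-10 (quaternary) and C-5 while both enantiomers of racemic 3 are consumed.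

Step 4
Reactants: 6 Diels–Alder adduct
Product: 8 cis-fused chloropropyl δ-lactone (both C-4 epimers), via hydroxy ester 7 (not isolated)
Conditions: NaBH4, MeOH, 0 °C; then p-TsOH (cat.), PhMe, 80 °C
Reagents that add atoms: none
Why: Chemoselective NaBH4 reduction of the neopentyl aldehyde leaves ester, chloride and alkene untouched, and the primary alcohol, held cis to the ester side chain, closes the δ-lactone by acid-catalysed transesterification.

Step 5
Reactants: 8 cis-fused chloropropyl δ-lactone
Product: 10 tricyclic lactone alkene (lactone core with C-6=C-7), via potassium lactone enolate 9 (not isolated)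
Conditions: KN(SiMe3)2, THF/DMPU, −78 °C → rt
Reagents that add atoms: none
Why: In this intramolecular enolate alkylation (6-exo-tet) both C-4 epimers give the same planar enolate, and the three-carbon tether anchored on C-10 can reach C-4 only from its own face, so ring A closes stereoconvergently to the bridged bicyclo[3.3.1] lactone with the single C-4 configuration of the target.

Step 6
Reactants: 10 tricyclic lactone alkene
Product: 11 tricyclic enone (C-6=C-7–C-8=O)
Conditions: Rh2(cap)4 (dirhodium tetrakis(caprolactamate), 1 mol%), t-BuOOH (70% aq.), K2CO3, CH2Cl2, rt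
Reagents that add atoms: tert-butyl hydroperoxide, CC(C)(C)OO
Why: Dirhodium-catalysed allylic oxidation with tert-butyl hydroperoxide converts the only allylic methylene (C-8) into the enone carbonyl, the alternative allylic hydrogen at C-5 being tertiary and flanked by two quaternary carbons.

Step 7
Reactants: 11 tricyclic enone
Product: 13 dienyl triflate (8-triflyloxy-6,8-diene), via potassium dienolate 12 (not isolated)
Conditions: KN(SiMe3)2, THF, −78 °C; then PhNTf2, −78 → 0 °C
Reagents that add atoms: N-phenylbis(trifluoromethanesulfonimide), O=S(=O)(N(c1ccccc1)S(=O)(=O)C(F)(F)F)C(F)(F)F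
Why: Kinetic deprotonation of the enone at its only α' position (C-9) gives the cross-conjugated dienolate, which is trapped on oxygen as the 2-triflyloxy-1,3-diene.

Step 8
Reactants: 13 dienyl triflate
Product: 14 dienyl iodide (8-iodo-6,8-diene)
Conditions: Ni(cod)2 (10 mol%), NaI, DMA/THF, rt
Reagents that add atoms: sodium iodide, [Na+].[I-]
Why: Nickel-catalysed halide exchange of an enol triflate (oxidative addition to zerovalent nickel, triflate–iodide metathesis, reductive elimination) gives the alkenyl iodide needed for fast lithium–halogen exchange and tolerates the lactone.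

Step 9
Reactants: 14 dienyl iodide; 15 di-tert-butyl squarate
Product: 18 4-dienyl-2,3-di-tert-butoxy-4-(trimethylsilyloxy)cyclobutenone, via alkenyllithium 16 (not isolated), via lithium alkoxide 17 (not isolated)
Conditions: t-BuLi (2 equiv), Et2O/THF, −78 °C; then 15, THF, −78 °C; then Me3SiCl, −78 → 0 °C
Reagents that add atoms: chlorotrimethylsilane, C[Si](C)(C)Cl
Why: Lithium–iodine exchange at −78 °C is much faster than attack on the hindered, pivalate-like lactone, the alkenyllithium adds 1,2 to one of the two equivalent squarate carbonyls, and the tertiary alkoxide is silylated in situ so that this carbinol cannot ionise in step 10; the new carbinol centre forms as a mixture and is destroyed in step 11.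

Step 10
Reactants: 18 4-dienyl-2,3-di-tert-butoxy-4-(trimethylsilyloxy)cyclobutenone
Product: 21 4-dienyl-2-tert-butoxy-3-isopropyl-4-(trimethylsilyloxy)cyclobutenone, via tertiary lithium alkoxide 19 (not isolated), via tertiary trifluoroacetate 20 (not isolated)
Conditions: i-PrLi, THF, −78 °C; then (CF3CO)2O, −78 → 0 °C; aq. NaHCO3
Reagents that add atoms: isopropyllithium, [Li]C(C)C
Why: In this sequential squarate functionalisation isopropyllithium adds to the strained cyclobutenone carbonyl in preference to the lactone, and O-trifluoroacetylation triggers ionisation to an allyl cation stabilised by the distal tert-butoxy group, which loses isobutene to give the 1,3-transposed cyclobutenone with the carbonyl next to the tert-butoxy carbon and the isopropyl carbon next to the silyloxy carbinol.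

Step 11
Reactants: 21 4-dienyl-2-tert-butoxy-3-isopropyl-4-(trimethylsilyloxy)cyclobutenone
Product: 25 12-tert-butoxy-11,14-quinone, via dienylketene 22 (not isolated), via cyclohexadienone 23 (not isolated), via silylated hydroquinone 24 (not isolated)
Conditions: PhMe, 110 °C; then PhI(OAc)2, MeCN/H2O, 0 °C
Reagents that add atoms: none
Why: Heating opens the cyclobutenone by a conrotatory 4π electrocyclic reaction in which the silyloxy group rotates outwards, so the ring B dienyl group is placed cis to the ketene in 22. The ketene carbon C-11 then bonds to the ring B vinyl carbon C-9 in a thermal disrotatory 6π electrocyclisation that closes the six-membered ring C (C-8, C-9, C-11 to C-14), and dienone 23 aromatises by tautomerisation to the mono-silylated hydroquinone 24, which PhI(OAc)2 oxidises to the para-quinone. The closest known reaction type is the Moore rearrangement of 4-alkenyl-4-hydroxycyclobutenones to hydroquinones and quinones. No new stereocentre survives, since C-9 is sp3 only transiently and C-4, C-5 and C-10 are not touched. The step needs a defined substituent pattern and a single closure mode: the first is fixed by the cyclobutenone from step 10 (carbonyl flanked by the tert-butoxy carbon, hence O-t-Bu at C-12 and isopropyl at C-13), the second by the fact that only C-8=C-9 is conjugated 1,3,5 with the ketene, with H-9 inside and the quaternary C-10 outside the cyclising triene.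

Step 12
Reactants: 25 12-tert-butoxy-11,14-quinone
Product: 26 12-hydroxy-11,14-quinone
Conditions: CF3CO2H, CH2Cl2, 0 °C → rt
Reagents that add atoms: none
Why: Acidolysis of the tert-butyl vinylogous ester (loss of isobutene via the tert-butyl cation) unmasks the hydroxyquinone under conditions that leave the lactone and the C-6=C-7 alkene intact.

Step 13
Reactants: 26 12-hydroxy-11,14-quinone
Product: 27 (4S,5R,10R)-12-acetoxy-11,14-dioxoabieta-6,8,12-trien-19,20-olide (target)
Conditions: Ac2O, pyridine, DMAP (cat.), CH2Cl2, 0 °C → rt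
Reagents that add atoms: acetic anhydride, CC(=O)OC(C)=O
Why: O-Acylation of the acidic 2-hydroxy-1,4-quinone under nucleophilic catalysis gives the enol acetate of the target without affecting any stereocentre.

**Compound list**

1 | methyl sorbate, methyl (2E,4E)-hexa-2,4-dienoate | C/C=C/C=C/C(=O)OC | starting material
2 | lithium trienolate of 1, lithium (3E)-1-methoxyhexa-1,3,5-trien-1-olate | C=C/C=C/C=C(O[Li])OC | intermediate
3 | methyl (3E)-2-methylhexa-3,5-dienoate, racemic | C=C/C=C/C(C)C(=O)OC | intermediate
4 | 5-chloropentanal | O=CCCCCCl | starting material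
5 | 5-chloro-2-methylidenepentanal | C=C(CCCCl)C=O | intermediate
6 | methyl 2-[(1S,6R)-6-(3-chloropropyl)-6-formylcyclohex-2-en-1-yl]propanoate, formyl cis to the propanoate-bearing carbon, both epimers at the propanoate α-carbon | O=C[C@@]1(CCCCl)CCC=C[C@H]1C(C)C(=O)OC | intermediate
7 | methyl 2-[(1S,6R)-6-(3-chloropropyl)-6-(hydroxymethyl)cyclohex-2-en-1-yl]propanoate | OC[C@@]1(CCCCl)CCC=C[C@H]1C(C)C(=O)OC | intermediate
8 | (4aS,8aR)-8a-(3-chloropropyl)-4-methyl-1,4,4a,7,8,8a-hexahydro-3H-isochromen-3-one, cis-fused δ-lactone, both C-4 epimers | ClCCC[C@@]12COC(=O)C(C)[C@@H]1C=CCC2 | intermediate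
9 | potassium enolate of lactone 8 | ClCCC[C@@]12COC(O[K])=C(C)[C@@H]1C=CCC2 | intermediate
10 | tricyclic lactone alkene: lactone core (4α-CH3, C-19(=O)–O–C-20 bridge on the β face of C-4 and C-10, 5α-H) with C-6=C-7, CH2 at C-8 and C-9 | C2C[C@]13CCC[C@](C)(C(=O)OC1)[C@@H]3C=C2 | intermediate
11 | tricyclic enone: lactone core with C-6=C-7 and C-8 ketone | O=C2C[C@]13CCC[C@](C)(C(=O)OC1)[C@@H]3C=C2 | intermediate
12 | potassium dienolate of 11 (C-6=C-7, C-8(OK)=C-9) | [K]OC2=C[C@]13CCC[C@](C)(C(=O)OC1)[C@@H]3C=C2 | intermediate
13 | dienyl triflate: lactone core with C-6=C-7 and C-8(OTf)=C-9 | O=S(=O)(OC2=C[C@]13CCC[C@](C)(C(=O)OC1)[C@@H]3C=C2)C(F)(F)F | intermediate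
14 | dienyl iodide: lactone core with C-6=C-7 and C-8(I)=C-9 | IC2=C[C@]13CCC[C@](C)(C(=O)OC1)[C@@H]3C=C2 | intermediate
15 | di-tert-butyl squarate, 3,4-di-tert-butoxycyclobut-3-ene-1,2-dione | CC(C)(C)OC1=C(OC(C)(C)C)C(=O)C1=O | starting material
16 | alkenyllithium: lactone core with C-6=C-7 and C-8(Li)=C-9 | [Li]C2=C[C@]13CCC[C@](C)(C(=O)OC1)[C@@H]3C=C2 | intermediate
17 | lithium alkoxide of the squarate adduct: 2,3-di-tert-butoxy-4-(lithiooxy)-4-(dien-8-yl)cyclobut-2-en-1-one | CC(C)(C)OC1=C(OC(C)(C)C)C(O[Li])(C1=O)C2=C[C@]34CCC[C@](C)(C(=O)OC3)[C@@H]4C=C2 | intermediate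
18 | 2,3-di-tert-butoxy-4-(dien-8-yl)-4-(trimethylsilyloxy)cyclobut-2-en-1-one, either configuration at the carbinol carbon | CC(C)(C)OC1=C(OC(C)(C)C)C(O[Si](C)(C)C)(C1=O)C2=C[C@]34CCC[C@](C)(C(=O)OC3)[C@@H]4C=C2 | intermediate
19 | lithium 2,3-di-tert-butoxy-4-(dien-8-yl)-1-isopropyl-4-(trimethylsilyloxy)cyclobut-2-en-1-olate | CC(C)(C)OC1=C(OC(C)(C)C)C(O[Si](C)(C)C)(C1(O[Li])C(C)C)C2=C[C@]34CCC[C@](C)(C(=O)OC3)[C@@H]4C=C2 | intermediate
20 | tertiary trifluoroacetate of 19 | CC(C)(C)OC1=C(OC(C)(C)C)C(O[Si](C)(C)C)(C1(OC(=O)C(F)(F)F)C(C)C)C2=C[C@]34CCC[C@](C)(C(=O)OC3)[C@@H]4C=C2 | intermediate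
21 | 2-tert-butoxy-4-(dien-8-yl)-3-isopropyl-4-(trimethylsilyloxy)cyclobut-2-en-1-one | CC(C)(C)OC1=C(C(C)C)C(O[Si](C)(C)C)(C1=O)C2=C[C@]34CCC[C@](C)(C(=O)OC3)[C@@H]4C=C2 | intermediate
22 | dienylketene: O=C(11)=C(12)(O-t-Bu)–C(13)(i-Pr)=C(14)(OSiMe3)–C(8)=C(9), dienyl group cis to the ketene | O=C=C(OC(C)(C)C)C(C(C)C)=C(O[Si](C)(C)C)C2=C[C@]13CCC[C@](C)(C(=O)OC1)[C@@H]3C=C2 | intermediate
23 | cyclohexadienone: ring C closed, C-11 ketone, C-9 sp3 (H), C-12=C-13 and C-14=C-8 | CC(C)(C)OC1=C(C(C)C)C(O[Si](C)(C)C)=C2C(C1=O)[C@]13CCC[C@](C)(C(=O)OC1)[C@@H]3C=C2 | intermediate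
24 | silylated hydroquinone: aromatic ring C with 11-OH, 12-O-t-Bu, 13-i-Pr, 14-OSiMe3; C-6=C-7 | CC(C)(C)OC1=C(C(C)C)C(O[Si](C)(C)C)=C2C(=C1O)[C@]13CCC[C@](C)(C(=O)OC1)[C@@H]3C=C2 | intermediate
25 | 12-tert-butoxy-11,14-dioxoabieta-6,8,12-trien-19,20-olide | CC(C)(C)OC1=C(C(C)C)C(=O)C2=C(C1=O)[C@]13CCC[C@](C)(C(=O)OC1)[C@@H]3C=C2 | intermediate
26 | 12-hydroxy-11,14-dioxoabieta-6,8,12-trien-19,20-olide | OC1=C(C(C)C)C(=O)C2=C(C1=O)[C@]13CCC[C@](C)(C(=O)OC1)[C@@H]3C=C2 | intermediate
27 | (4S,5R,10R)-12-acetoxy-11,14-dioxoabieta-6,8,12-trien-19,20-olide | CC(=O)OC1=C(C(C)C)C(=O)C2=C(C1=O)[C@]13CCC[C@](C)(C(=O)OC1)[C@@H]3C=C2 | target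

**Count**

Total steps: 13. Longest linear sequence: 12 steps (1 → 3 → 6 → 8 → 10 → 11 → 13 → 14 → 18 → 21 → 25 → 26 → 27).

**Steps most likely to fail, with fallbacks**

Step 3. The risk is insufficient formyl-endo selectivity, or a mismatched pairing of the chiral catalyst with one enantiomer of the racemic diene, either of which would leave the C-5 epimer in the material. The fallback replaces endo control by chirality transfer. Setting out from 5, the same catalyst-controlled Diels–Alder reaction is run with 2-(trimethylsilyloxy)buta-1,3-diene, which creates only the quaternary centre and should give (R)-1-(3-chloropropyl)-4-(trimethylsilyloxy)cyclohex-3-ene-1-carbaldehyde F1. Saegusa oxidation with Pd(OAc)2 in MeCN should give (R)-1-(3-chloropropyl)-4-oxocyclohex-2-ene-1-carbaldehyde F2. Reduction of both carbonyl groups with BH3·SMe2 and the (S)-Me-CBS oxazaborolidine should give, by reagent control at the enone, (1R,4R)-4-(3-chloropropyl)-4-(hydroxymethyl)cyclohex-2-en-1-ol F3, in which the allylic hydroxyl is cis to the hydroxymethyl group. A Johnson–Claisen rearrangement with triethyl orthopropionate and catalytic propionic acid at 140 °C then forms the C-4–C-5 bond suprafacially on the face of the departing allylic oxygen and moves the alkene to C-6=C-7, giving ethyl 2-[(1S,6R)-6-(3-chloropropyl)-6-(hydroxymethyl)cyclohex-2-en-1-yl]propanoate F4. Acid-catalysed lactonisation of F4 comes back to the route at 8.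

Step 6. The risk is hydrogen abstraction at the tertiary allylic C-5, or attack of the peroxyl radical at C-6, giving transposed or over-oxidised material. The fallback uses a pericyclic instead of a radical manifold. From 10, SeO2 (catalytic) with t-BuOOH in CH2Cl2 hydroxylates the allylic methylene by an ene reaction followed by a [2,3]-sigmatropic shift. By the usual preference for CH2 over CH this should give the 8-hydroxy tricyclic lactone (allylic alcohol, either C-8 epimer) F5, and Dess–Martin oxidation of F5 comes back to the route at 11.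

Step 10. The risk is reduction by β-hydride transfer or sluggish addition of the secondary alkyllithium at the hindered cyclobutenone carbonyl, or competing attack on the lactone. The fallback postpones the isopropyl group. From 18, LiAlH(O-t-Bu)3 in THF at −78 °C reduces only the cyclobutenone carbonyl to 2,3-di-tert-butoxy-4-(dien-8-yl)-4-(trimethylsilyloxy)cyclobut-2-en-1-ol F6. (CF3CO)2O then brings about the same transposition with loss of isobutene and gives 2-tert-butoxy-4-(dien-8-yl)-4-(trimethylsilyloxy)cyclobut-2-en-1-one F7. Thermolysis in toluene and PhI(OAc)2 oxidation as in step 11, with the same C-9–C-11 closure, give 12-tert-butoxy-11,14-dioxo-15,16,17-trinorabieta-6,8,12-trien-19,20-olide F8. CF3CO2H gives the corresponding 12-hydroxyquinone lacking the isopropyl group F9. A silver-catalysed decarboxylative radical alkylation of the Minisci type (isobutyric acid, AgNO3, (NH4)2S2O8, MeCN/H2O, 60 °C) then introduces the isopropyl group at the only free quinone position C-13 and comes back to the route at 26.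

**Further compounds**

F1 | step 3 | (R)-1-(3-chloropropyl)-4-(trimethylsilyloxy)cyclohex-3-ene-1-carbaldehyde | O=C[C@]1(CCCCl)CC=C(O[Si](C)(C)C)CC1
F2 | step 3 | (R)-1-(3-chloropropyl)-4-oxocyclohex-2-ene-1-carbaldehyde | O=C[C@]1(CCCCl)C=CC(=O)CC1
F3 | step 3 | (1R,4R)-4-(3-chloropropyl)-4-(hydroxymethyl)cyclohex-2-en-1-ol | OC[C@]1(CCCCl)C=C[C@H](O)CC1
F4 | step 3 | ethyl 2-[(1S,6R)-6-(3-chloropropyl)-6-(hydroxymethyl)cyclohex-2-en-1-yl]propanoate | OC[C@@]1(CCCCl)CCC=C[C@H]1C(C)C(=O)OCC
F5 | step 6 | 8-hydroxy tricyclic lactone, allylic alcohol of the lactone core with C-6=C-7 | OC2C[C@]13CCC[C@](C)(C(=O)OC1)[C@@H]3C=C2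
F6 | step 10 | 2,3-di-tert-butoxy-4-(dien-8-yl)-4-(trimethylsilyloxy)cyclobut-2-en-1-ol | CC(C)(C)OC1=C(OC(C)(C)C)C(O[Si](C)(C)C)(C1O)C2=C[C@]34CCC[C@](C)(C(=O)OC3)[C@@H]4C=C2
F7 | step 10 | 2-tert-butoxy-4-(dien-8-yl)-4-(trimethylsilyloxy)cyclobut-2-en-1-one | CC(C)(C)OC1=CC(O[Si](C)(C)C)(C1=O)C2=C[C@]34CCC[C@](C)(C(=O)OC3)[C@@H]4C=C2
F8 | step 10 | 12-tert-butoxy-11,14-dioxo-15,16,17-trinorabieta-6,8,12-trien-19,20-olide | CC(C)(C)OC1=CC(=O)C2=C(C1=O)[C@]13CCC[C@](C)(C(=O)OC1)[C@@H]3C=C2
F9 | step 10 | 12-hydroxy-11,14-dioxo-15,16,17-trinorabieta-6,8,12-trien-19,20-olide | OC1=CC(=O)C2=C(C1=O)[C@]13CCC[C@](C)(C(=O)OC1)[C@@H]3C=C2
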